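Ring A is disconnected into a 1,3-diyne and a propiolate alkyne joined by a CH2–O–C(=O) tether. The route exploits the fact that, in ring A, the C5 hydroxymethyl and the C6 alkynyl carbon are ortho (a latent phthalide) and that C3 and C4 carry only hydrogen (a latent, reduced aryne). In one thermal operation the triyne ester 13 forms C5–C6 and C1–C2, closes ring A and the lactone, and the C3–C4 aryne is reduced by cyclooctane. Precursor 13 is the ester of a ring B aryl pentadiynol (phenols as pivalates) with a 4-methoxy-4,4-diarylbutynoic acid (phenols as MOM ethers) that already holds C7.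

Key step: step 10

Assumption: the target is taken as the open para-quinone methide drawn; a ring-chain isomer formed by addition of the ring B 2'-OH to C7 would share the C7 cation and is expected to reopen to the quinone methide on neutralisation.

Step 1
Reactants: 1 4-bromoresorcinol
Product: 2 4-bromo-1,3-phenylene bis(2,2-dimethylpropanoate)
Conditions: PivCl, Et3N, DMAP (cat.), CH2Cl2, 0 °C to rt
Reagents that add atoms: pivaloyl chloride, CC(C)(C)C(Cl)=O
Why: DMAP-catalysed O-acylation of both phenols with an acid chloride should be fast and gives hindered aryl esters whose oxygens are poor nucleophiles for all later steps up to the aryne.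

Step 2
Reactants: 2 4-bromo-1,3-phenylene bis(2,2-dimethylpropanoate)
Product: 3 4-[(trimethylsilyl)ethynyl]-1,3-phenylene bis(2,2-dimethylpropanoate)
Conditions: Me3SiC≡CH, PdCl2(PPh3)2 (cat.), CuI (cat.), Et3N, THF, 65 °C
Reagents that add atoms: ethynyltrimethylsilane, C#C[Si](C)(C)C
Why: Sonogashira coupling of the aryl bromide with a silyl-capped acetylene under a non-nucleophilic tertiary amine should leave the aryl pivalates intact, which matters because a free 2-hydroxyaryl alkyne would cyclise to a benzofuran.

Step 3
Reactants: 3 4-[(trimethylsilyl)ethynyl]-1,3-phenylene bis(2,2-dimethylpropanoate)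
Product: 4 4-(bromoethynyl)-1,3-phenylene bis(2,2-dimethylpropanoate)
Conditions: NBS, AgNO3 (cat.), acetone, rt, dark
Reagents that add atoms: N-bromosuccinimide, O=C1CCC(=O)N1Br
Why: Silver-catalysed desilylative bromination converts the alkynyl C–Si bond directly into C–Br through a silver acetylide under neutral conditions, so no basic methanolysis that could strip the aryl esters is needed.

Step 4
Reactants: 4 4-(bromoethynyl)-1,3-phenylene bis(2,2-dimethylpropanoate); 5 propargyl alcohol (prop-2-yn-1-ol, used in excess)
Product: 6 4-(5-hydroxypenta-1,3-diyn-1-yl)-1,3-phenylene bis(2,2-dimethylpropanoate)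
Conditions: PdCl2(PPh3)2 (cat.), CuI (cat.), i-Pr2NH, THF, 0 °C to rt
Reagents that add atoms: none
Why: This is a Pd/Cu-catalysed Cadiot–Chodkiewicz-type cross-coupling of a 1-bromoalkyne with a terminal alkyne, in which a hindered secondary amine replaces the usual primary amine to spare the aryl pivalates and excess propargyl alcohol suppresses homocoupling of 4.

Step 5
Reactants: 7 4,4'-dihydroxybenzophenone
Product: 8 bis[4-(methoxymethoxy)phenyl]methanone
Conditions: MOMCl, i-Pr2NEt, DMF, 0 °C to rt
Reagents that add atoms: chloromethyl methyl ether, COCCl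
Why: O-Alkylation of the phenols (Williamson-type) gives MOM acetals that withstand Grignard, organolithium, hydride and basic reagents and are removed in the final acid step.

Step 6
Reactants: 8 bis[4-(methoxymethoxy)phenyl]methanone
Product: 9 1,1-bis[4-(methoxymethoxy)phenyl]prop-2-yn-1-ol
Conditions: HC≡CMgBr, THF, 0 °C to rt; then H2O
Reagents that add atoms: ethynylmagnesium bromide, C#C[Mg]Br
Why: 1,2-Addition of an alkynyl Grignard reagent to a non-enolisable diaryl ketone should be clean, and the new carbinol carbon carries two identical aryl groups so no stereocentre arises.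

Step 7
Reactants: 9 1,1-bis[4-(methoxymethoxy)phenyl]prop-2-yn-1-ol
Product: 10 1,1'-(1-methoxyprop-2-yne-1,1-diyl)bis[4-(methoxymethoxy)benzene]
Conditions: NaH, MeI, THF, 0 °C to rt
Reagents that add atoms: iodomethane, CI
Why: Williamson etherification of the tertiary sodium alkoxide with MeI should be selective because NaH in THF does not deprotonate the alkyne C–H at a useful rate.

Step 8
Reactants: 10 1,1'-(1-methoxyprop-2-yne-1,1-diyl)bis[4-(methoxymethoxy)benzene]
Product: 12 4-methoxy-4,4-bis[4-(methoxymethoxy)phenyl]but-2-ynoic acid, via lithium acetylide 11 (not isolated)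
Conditions: n-BuLi, THF, −78 °C; CO2, −78 to 0 °C; cold dilute HCl to pH 4
Reagents that add atoms: carbon dioxide, O=C=O
Why: Deprotonation of the terminal alkyne and carboxylation of the lithium acetylide is the standard entry to 3-substituted propiolic acids, and a brief cold work-up at pH 4 should keep the MOM acetals and the tertiary methyl ether intact.

Step 9
Reactants: 12 4-methoxy-4,4-bis[4-(methoxymethoxy)phenyl]but-2-ynoic acid; 6 4-(5-hydroxypenta-1,3-diyn-1-yl)-1,3-phenylene bis(2,2-dimethylpropanoate)
Product: 13 5-[2,4-bis(pivaloyloxy)phenyl]penta-2,4-diyn-1-yl 4-methoxy-4,4-bis[4-(methoxymethoxy)phenyl]but-2-ynoate (triyne ester)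
Conditions: DCC, DMAP (cat.), CH2Cl2, 0 °C
Reagents that add atoms: none
Why: Steglich esterification (carbodiimide activation, catalytic DMAP) joins the ynoic acid to the primary propargylic alcohol under neutral conditions, with low temperature and low DMAP loading limiting conjugate addition to the ynoate.

Step 10
Reactants: 13 triyne ester
Product: 15 6-[2,4-bis(pivaloyloxy)phenyl]-7-{methoxybis[4-(methoxymethoxy)phenyl]methyl}isobenzofuran-1(3H)-one (ring A phthalide), via ring A benzyne 14 (not isolated)
Conditions: cyclooctane (0.01 M), 140 °C, Ar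
Reagents that add atoms: none
Why: On heating, the 1,3-diyne (four-carbon partner) and the ynoate alkyne (two-carbon partner) of 13 undergo a hexadehydro-Diels–Alder reaction in its stepwise diradical form: the diyne carbon next to OCH2 bonds first to the ynoate carbon next to C=O (C5–C6), and radical recombination then forms C1–C2 to give benzyne 14 with the strained bond across C3–C4. The closest known reaction type is the thermal cycloisomerisation of ester-tethered triynes to phthalide-fused benzynes with reductive capture by a cycloalkane. The five-membered lactone closes through the three-atom CH2–O–C(=O) tether in the first bond-forming event, and the six-membered ring A closes in the second, completing a formal intramolecular [4+2] union. Cyclooctane then hands two vicinal hydrogens to C3 and C4 in one concerted transfer and leaves as cis-cyclooctene; no stereocentre is created. The step needs the aryne to be captured by solvent and not by the ring B oxygen at C2' or by a second substrate molecule, which is secured by the weakly nucleophilic, delocalised pivalate oxygen, by cyclooctane being the bulk medium and by high dilution. Regiochemistry needs no control because the tether dictates which carbons meet.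

Step 11
Reactants: 15 ring A phthalide
Product: 16 6-(2,4-dihydroxyphenyl)-7-{methoxybis[4-(methoxymethoxy)phenyl]methyl}-1,3-dihydroisobenzofuran-1-ol (lactol, racemic at the hemiacetal carbon)
Conditions: i-Bu2AlH (excess), CH2Cl2, −78 °C; MeOH, then aq. potassium sodium tartrate
Reagents that add atoms: none
Why: Partial reduction of a lactone by i-Bu2AlH stops at the aluminium hemiacetal at −78 °C while the same hydride reductively cleaves both aryl pivalates, the MOM acetals and the tertiary methyl ether being inert at this temperature; the lactol carbon forms as an uncontrolled racemic stereocentre that is erased in step 12.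

Step 12
Reactants: 16 lactol
Product: 18 3-ethynyl-4-(hydroxymethyl)-2-{methoxybis[4-(methoxymethoxy)phenyl]methyl}biphenyl-2',4'-diol, via open hydroxy aldehyde 17 (not isolated)
Conditions: dimethyl (1-diazo-2-oxopropyl)phosphonate, K2CO3, MeOH, rt to 40 °C
Reagents that add atoms: dimethyl (1-diazo-2-oxopropyl)phosphonate, COP(=O)(OC)C(=[N+]=[N-])C(C)=O
Why: In this Ohira–Bestmann (Seyferth–Gilbert) homologation the lactol opens to aldehyde 17, which condenses with the diazomethylphosphonate anion made in the flask, loses N2 and undergoes a 1,2-hydrogen shift to the terminal alkyne; the free phenols merely sit as phenoxides and any residual aryl pivalate would be methanolysed under the same conditions.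

Step 13
Reactants: 18 3-ethynyl-4-(hydroxymethyl)-2-{methoxybis[4-(methoxymethoxy)phenyl]methyl}biphenyl-2',4'-diol; 19 4-iodophenol
Product: 20 4-(hydroxymethyl)-3-[(4-hydroxyphenyl)ethynyl]-2-{methoxybis[4-(methoxymethoxy)phenyl]methyl}biphenyl-2',4'-diol
Conditions: Pd(PPh3)4 (cat.), CuI (cat.), Et3N, DMF (degassed), rt to 40 °C
Reagents that add atoms: none
Why: Sonogashira coupling of a terminal alkyne with an aryl iodide tolerates free phenols and the benzylic alcohol, and the iodide allows near-ambient temperature, which limits cycloisomerisation of the ortho-alkynyl benzyl alcohol.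

Step 14
Reactants: 20 4-(hydroxymethyl)-3-[(4-hydroxyphenyl)ethynyl]-2-{methoxybis[4-(methoxymethoxy)phenyl]methyl}biphenyl-2',4'-diol
Product: 22 selaginellin F, via triarylmethyl cation 21 (not isolated)
Conditions: HCl (aq.), MeOH, rt to 40 °C, Ar; then aq. NaHCO3
Reagents that add atoms: none
Why: Acid-catalysed acetal methanolysis removes both MOM groups and the doubly para-oxygenated triarylmethyl methyl ether ionises (SN1) to cation 21, which on neutralisation loses a phenolic proton to give the fuchsone-type quinone methide; the exocyclic alkene has no E/Z issue because the dienone ring is symmetric.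

Compound list
1 | 4-bromoresorcinol (4-bromobenzene-1,3-diol) | Oc1ccc(Br)c(O)c1 | starting material
2 | 4-bromo-1,3-phenylene bis(2,2-dimethylpropanoate) | CC(C)(C)C(=O)Oc1ccc(Br)c(OC(=O)C(C)(C)C)c1 | intermediate
3 | 4-[(trimethylsilyl)ethynyl]-1,3-phenylene bis(2,2-dimethylpropanoate) | CC(C)(C)C(=O)Oc1ccc(C#C[Si](C)(C)C)c(OC(=O)C(C)(C)C)c1 | intermediate
4 | 4-(bromoethynyl)-1,3-phenylene bis(2,2-dimethylpropanoate) | CC(C)(C)C(=O)Oc1ccc(C#CBr)c(OC(=O)C(C)(C)C)c1 | intermediate
5 | propargyl alcohol (prop-2-yn-1-ol) | C#CCO | starting material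
6 | 4-(5-hydroxypenta-1,3-diyn-1-yl)-1,3-phenylene bis(2,2-dimethylpropanoate) | CC(C)(C)C(=O)Oc1ccc(C#CC#CCO)c(OC(=O)C(C)(C)C)c1 | intermediate
7 | 4,4'-dihydroxybenzophenone | O=C(c1ccc(O)cc1)c1ccc(O)cc1 | starting material
8 | bis[4-(methoxymethoxy)phenyl]methanone | COCOc1ccc(cc1)C(=O)c1ccc(OCOC)cc1 | intermediate
9 | 1,1-bis[4-(methoxymethoxy)phenyl]prop-2-yn-1-ol | C#CC(O)(c1ccc(OCOC)cc1)c1ccc(OCOC)cc1 | intermediate
10 | 1,1'-(1-methoxyprop-2-yne-1,1-diyl)bis[4-(methoxymethoxy)benzene] | C#CC(OC)(c1ccc(OCOC)cc1)c1ccc(OCOC)cc1 | intermediate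
11 | lithium acetylide of 10 (not isolated) | [Li]C#CC(OC)(c1ccc(OCOC)cc1)c1ccc(OCOC)cc1 | intermediate
12 | 4-methoxy-4,4-bis[4-(methoxymethoxy)phenyl]but-2-ynoic acid | OC(=O)C#CC(OC)(c1ccc(OCOC)cc1)c1ccc(OCOC)cc1 | intermediate
13 | 5-[2,4-bis(pivaloyloxy)phenyl]penta-2,4-diyn-1-yl 4-methoxy-4,4-bis[4-(methoxymethoxy)phenyl]but-2-ynoate | CC(C)(C)C(=O)Oc1ccc(C#CC#CCOC(=O)C#CC(OC)(c2ccc(OCOC)cc2)c2ccc(OCOC)cc2)c(OC(=O)C(C)(C)C)c1 | intermediate
14 | phthalide-fused ring A benzyne, strained bond across C3–C4 (not isolated) | O=C1OCC2=C1C(C(OC)(c1ccc(OCOC)cc1)c1ccc(OCOC)cc1)=C(c1ccc(OC(=O)C(C)(C)C)cc1OC(=O)C(C)(C)C)C#C2 | intermediate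
15 | 6-[2,4-bis(pivaloyloxy)phenyl]-7-{methoxybis[4-(methoxymethoxy)phenyl]methyl}isobenzofuran-1(3H)-one | O=C1OCc2ccc(-c3ccc(OC(=O)C(C)(C)C)cc3OC(=O)C(C)(C)C)c(C(OC)(c3ccc(OCOC)cc3)c3ccc(OCOC)cc3)c12 | intermediate
16 | 6-(2,4-dihydroxyphenyl)-7-{methoxybis[4-(methoxymethoxy)phenyl]methyl}-1,3-dihydroisobenzofuran-1-ol, racemic at C1 of the lactol | OC1OCc2ccc(-c3ccc(O)cc3O)c(C(OC)(c3ccc(OCOC)cc3)c3ccc(OCOC)cc3)c12 | intermediate
17 | 2',4'-dihydroxy-4-(hydroxymethyl)-2-{methoxybis[4-(methoxymethoxy)phenyl]methyl}biphenyl-3-carbaldehyde (not isolated) | O=Cc1c(CO)ccc(-c2ccc(O)cc2O)c1C(OC)(c1ccc(OCOC)cc1)c1ccc(OCOC)cc1 | intermediate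
18 | 3-ethynyl-4-(hydroxymethyl)-2-{methoxybis[4-(methoxymethoxy)phenyl]methyl}biphenyl-2',4'-diol | C#Cc1c(CO)ccc(-c2ccc(O)cc2O)c1C(OC)(c1ccc(OCOC)cc1)c1ccc(OCOC)cc1 | intermediate
19 | 4-iodophenol | Oc1ccc(I)cc1 | starting material
20 | 4-(hydroxymethyl)-3-[(4-hydroxyphenyl)ethynyl]-2-{methoxybis[4-(methoxymethoxy)phenyl]methyl}biphenyl-2',4'-diol | OCc1ccc(-c2ccc(O)cc2O)c(C(OC)(c2ccc(OCOC)cc2)c2ccc(OCOC)cc2)c1C#Cc1ccc(O)cc1 | intermediate
21 | bis(4-hydroxyphenyl)(aryl)methyl cation at C7, as its chloride (not isolated) | OCc1ccc(-c2ccc(O)cc2O)c([C+](c2ccc(O)cc2)c2ccc(O)cc2)c1C#Cc1ccc(O)cc1.[Cl-] | intermediate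
22 | selaginellin F (no stereocentre) | O=C1C=CC(=C(c2ccc(O)cc2)c2c(-c3ccc(O)cc3O)ccc(CO)c2C#Cc2ccc(O)cc2)C=C1 | target

Total step count: 14. Longest linear sequence: 10 steps (steps 1–4 or 5–8, then 9–14).

Steps most likely to fail

Step 10. The aryne may be consumed by capture at the neighbouring ring B pivalate oxygen or by oligomerisation before cyclooctane delivers two hydrogens, or the slowly cyclising ester-tethered triyne may decompose at the temperature required. The fallback splits the reduction into a polar capture and a separate reduction. It sets out from 13, which is heated in chlorobenzene with excess triethylammonium bromide, so that bromide adds to the aryne and the ammonium ion protonates the resulting aryl anion (hydrohalogenation of an aryne). This should give the ring A bromophthalide F1, with bromine expected at C3, the aryne carbon remote from the lactone fusion. Radical hydrodebromination with Bu3SnH and AIBN in toluene at 80 °C then comes back to the route at 15.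

Step 12. Ring opening of the crowded lactol may be unfavourable, and the aldehyde, flanked by CH2OH and the triarylmethyl-type group, may condense more slowly than the diazophosphonate anion decomposes. The fallback sets out from 16 and uses a Wittig chloromethylenation with the more reactive non-stabilised ylide from (chloromethyl)triphenylphosphonium chloride and NaN(SiMe3)2 (excess, THF, −78 to 0 °C; lactols are standard Wittig substrates). This should give the chloroalkene F2 as an E/Z mixture (Z drawn). Dehydrochlorination with excess LiN(i-Pr)2 in THF then gives the terminal alkyne and comes back to the route at 18.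

Step 11. Complete pivalate cleavage may need warming that lets the aluminium hemiacetal collapse and over-reduce to the diol, or the Lewis-acidic aluminium phenoxide next to C7 may trigger ionisation of the C7 methyl ether. The fallback separates the two tasks. It sets out from 15: K2CO3 in MeOH at rt removes both pivalates to give the diphenol phthalide F3, and i-Bu2AlH at −78 °C (two equivalents being spent on the phenols) then reduces only the lactone, coming back to the route at 16.

Further compounds
F1 | step 10 | 5-bromo-6-[2,4-bis(pivaloyloxy)phenyl]-7-{methoxybis[4-(methoxymethoxy)phenyl]methyl}isobenzofuran-1(3H)-one | O=C1OCc2cc(Br)c(-c3ccc(OC(=O)C(C)(C)C)cc3OC(=O)C(C)(C)C)c(C(OC)(c3ccc(OCOC)cc3)c3ccc(OCOC)cc3)c12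
F2 | step 12 | (Z)-3-(2-chlorovinyl)-4-(hydroxymethyl)-2-{methoxybis[4-(methoxymethoxy)phenyl]methyl}biphenyl-2',4'-diol | Cl/C=C\c1c(CO)ccc(-c2ccc(O)cc2O)c1C(OC)(c1ccc(OCOC)cc1)c1ccc(OCOC)cc1
F3 | step 11 | 6-(2,4-dihydroxyphenyl)-7-{methoxybis[4-(methoxymethoxy)phenyl]methyl}isobenzofuran-1(3H)-one | O=C1OCc2ccc(-c3ccc(O)cc3O)c(C(OC)(c3ccc(OCOC)cc3)c3ccc(OCOC)cc3)c12
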